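The plan rests on cutting ring B (cyclohexenone, C5–C10) from ring A (cycloheptene, C1–C5, C10, C11) at the ring-fusion bond C5–C10 and at C7–C8. The key step exploits the 1,5-relation of C7 and C9 across C5–C10 and their 1,3-relation through C8: with C9 as a ketone, a regiodefined C10 enolate adds to C5 of a dienoate (closing ring A) and the relayed C8 enolate acylates at C7 (closing ring B), a Michael–Claisen (3+3) cascade. Its precursor is an open-chain, tartrate-derived trans-acetonide bearing a C9/C10 silyl enol ether and a (2E,4Z)-dienoate; C9 is deoxygenated afterwards.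

Key step: step 9

Locants used throughout: C1 (bears the angelate), C2 (bears the epoxyangelate), C3=C4(CH3), C5 and C10 (ring fusion), C6H2, C7 (C=O), C8(CH3)=C9, C11 (gem-dimethyl). With these locants the target is (1R,2R,5R,10S), cis-fused, with a (2R,3R)-2,3-dimethyloxirane-2-carboxylate on O2.

Remark (assumption): compounds 1, 4, 10 and 19 and all reagents are taken as purchased. The alkene geometry of enone 6 and of the silyl enol ether in 7–11 (drawn E and Z) has no bearing on the outcome, because C11 becomes a gem-dimethyl carbon and the enol ether is consumed as an enolate.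

Step 1
Reactants: 1 dimethyl (4S,5S)-2,2-dimethyl-1,3-dioxolane-4,5-dicarboxylate (acetonide of dimethyl D-tartrate)
Product: 2 (4S,5S)-N4,N5-dimethoxy-N4,N5,2,2-tetramethyl-1,3-dioxolane-4,5-dicarboxamide
Conditions: MeNH(OMe)·HCl, i-PrMgCl, THF, −20 °C
Reagents that add atoms: N,O-dimethylhydroxylamine hydrochloride, CNOC.Cl
Why: Aminolysis of both esters by the magnesium amide (Weinreb amide formation) should give the bis-amide without touching the two stereocentres, whose trans arrangement is also the thermodynamic one.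

Step 2
Reactants: 2 bis-Weinreb amide
Product: 3 (4S,5S)-5-acetyl-N-methoxy-N,2,2-trimethyl-1,3-dioxolane-4-carboxamide
Conditions: MeMgBr (1.1 equiv), THF, −15 °C; aq. NH4Cl
Reagents that add atoms: methylmagnesium bromide, C[Mg]Br
Why: Weinreb ketone synthesis in which the magnesium-chelated adduct of the first addition should deactivate the C2-symmetric substrate towards a second one, so that desymmetrising mono-addition gives the methyl ketone whose carbonyl carbon is C11.

Step 3
Reactants: 3 keto amide; 4 but-1-yne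
Product: 5 (4S,5S)-5-(2-hydroxyhex-3-yn-2-yl)-N-methoxy-N,2,2-trimethyl-1,3-dioxolane-4-carboxamide (both carbinol epimers)
Conditions: 4, n-BuLi, THF, −78 °C; then 3, −78 °C; aq. NH4Cl
Reagents that add atoms: none
Why: 1,2-Addition of the lithium acetylide should occur at the α-alkoxy ketone, which is far more electrophilic than the Weinreb amide at −78 °C, and the new carbinol centre is erased in step 4.

Step 4
Reactants: 5 tertiary propargylic alcohol
Product: 6 (4S,5R)-N-methoxy-N,2,2-trimethyl-5-[(2E)-4-oxohex-2-en-2-yl]-1,3-dioxolane-4-carboxamide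
Conditions: Ph3PAuNTf2 (2 mol%), MeOH (1 equiv), toluene, 25–50 °C
Reagents that add atoms: none
Why: The gold-catalysed Meyer–Schuster rearrangement (formal 1,3-hydroxyl shift) should deliver the β,β-disubstituted enone C11=C10–C9(=O)–C8 under conditions mild enough for the acetonide.

Step 5
Reactants: 6 enone
Product: 7 (4S,5R)-5-[(3Z)-4-(tert-butyldimethylsilyloxy)-2-methylhex-3-en-2-yl]-N-methoxy-N,2,2-trimethyl-1,3-dioxolane-4-carboxamide
Conditions: Me2CuLi (from MeLi and CuI), TBSCl, HMPA, THF, −78 → −30 °C; Et3N, aq. NaHCO3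
Reagents that add atoms: lithium dimethylcuprate, [Li+].C[Cu-]C; tert-butyldimethylsilyl chloride, CC(C)(C)[Si](C)(C)Cl
Why: Chlorosilane-assisted conjugate addition of the Gilman cuprate should make C11 the gem-dimethyl quaternary carbon (no stereocentre arises) and O-silylation traps the enolate regiospecifically as the C9=C10 silyl enol ether, which also masks the ketone.

Step 6
Reactants: 7 silyl enol ether amide
Product: 8 (4S,5R)-5-[(3Z)-4-(tert-butyldimethylsilyloxy)-2-methylhex-3-en-2-yl]-2,2-dimethyl-1,3-dioxolane-4-carbaldehyde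
Conditions: DIBAL-H, THF, −78 °C; Rochelle salt
Reagents that add atoms: none
Why: Weinreb amide reduction should stop at the aldehyde (C3) through the stable aluminium chelate, the silyl enol ether and the acetonide being inert to the hydride.

Step 7
Reactants: 8 aldehyde
Product: 9 tert-butyl{[(3Z)-5-{(4R,5R)-5-[(1Z)-2-iodoprop-1-en-1-yl]-2,2-dimethyl-1,3-dioxolan-4-yl}-5-methylhex-3-en-3-yl]oxy}dimethylsilane
Conditions: EtPPh3I, n-BuLi, THF, 20 °C; iodine, −78 °C; NaHMDS, −20 °C; then 8, −78 → 0 °C
Reagents that add atoms: ethyltriphenylphosphonium iodide, CC[P+](c1ccccc1)(c1ccccc1)c1ccccc1.[I-]; iodine, [I][I]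
Why: The Stork–Zhao-type Wittig olefination with the α-iodo ylide is kinetically Z-selective (iodine cis to the chain), which fixes the C3=C4 geometry that ring A requires.

Step 8
Reactants: 9 Z-vinyl iodide; 10 ethyl (2E)-3-(4,4,5,5-tetramethyl-1,3,2-dioxaborolan-2-yl)prop-2-enoate
Product: 11 ethyl (2E,4Z)-5-{(4R,5R)-5-[(3Z)-4-(tert-butyldimethylsilyloxy)-2-methylhex-3-en-2-yl]-2,2-dimethyl-1,3-dioxolan-4-yl}-4-methylpenta-2,4-dienoate
Conditions: Pd(PPh3)4 (5 mol%), K3PO4, THF–H2O, 25 °C
Reagents that add atoms: none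
Why: Suzuki–Miyaura coupling should proceed with retention at both alkenes to give the (2E,4Z)-dienoate, fast transmetalation outrunning carbopalladation of the hindered enol ether.

Step 9
Reactants: 11 silyl enol ether dienoate
Product: 15 cis-fused bicyclic silyloxy enone (ring B: C7–OSi(i-Pr)3, C7=C8, C9=O; 1,2-O-isopropylidene; 1R,2R,5R,10S), via ammonium enolate 12 (not isolated), via Michael adduct 13 (not isolated), via ammonium diketonate 14 (not isolated)
Conditions: TBAT (Bu4N[Ph3SiF2], 1.05 equiv), 4 Å MS, THF, −78 → 20 °C; then TIPSOTf (1.05 equiv), −78 °C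
Reagents that add atoms: triisopropylsilyl trifluoromethanesulfonate, CC(C)[Si](C(C)C)(C(C)C)OS(=O)(=O)C(F)(F)F
Why: Fluoride removes the silyl group and frees the C10 enolate regiospecifically (aprotic medium, so no drift to C8); this enolate closes ring A by a 7-exo-trig Michael addition to C5 of the dienoate, the ester enolate so formed passes its charge to C8 by proton transfer, and the C8 enolate closes ring B by a 6-exo-trig Claisen (Dieckmann-type) acylation at C7 with loss of ethoxide, the cascade being driven by the stable 2-methyl-1,3-diketonate, which TIPSOTf then silylates at its less hindered oxygen on C7. The closest known reaction type is the Michael–Claisen (3+3) synthesis of cyclohexane-1,3-diones from ketone enolates and enoates, combined with the fluoride-promoted Michael addition of silyl enol ethers. C5 is controlled by the substrate: attack must be perpendicular to the planar s-trans C3=C4–C5=C6 unit, and the trans-acetonide, whose oxygen on C2 lies in that plane, holds C1 and with it the C11–C10 tether on one face, so that H5 ends cis to H2. C10 is set in the same bond formation: with the non-coordinating ammonium counter-ion an open transition state is expected in which the enolate oxygen avoids the ester carbonyl, which puts C9 on the side of C4 and leads to the cis ring fusion, and the hindered C10–H is not exchanged before ring B closes. The step needs 1,4- rather than 1,6-addition and C10 rather than C8 as the first nucleophile: closure at C3 would give a cyclopentane trans-fused to the dioxolane, and C8 carries no charge until the C5–C10 bond exists.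

Step 10
Reactants: 15 bicyclic silyloxy enone
Product: 18 (1R,2R,5R,10S)-1,2-dihydroxy-4,8,11,11-tetramethyl cis-fused bicyclic enone (C3=C4; C7=O; C8=C9), via allylic alcohol 16 (not isolated), via enone acetonide 17 (not isolated)
Conditions: DIBAL-H, CH2Cl2, −78 °C; then 1 M HCl, THF–H2O, 20 °C
Reagents that add atoms: none
Why: Stork–Danheiser transposition, in which 1,2-reduction of the C9 carbonyl of the vinylogous silyl ester is followed by acid unveiling of the C7 ketone with loss of the C9 oxygen (C8=C9 forms), the same aqueous acid hydrolysing the acetonide while C5 and C10 stay untouched.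

Step 11
Reactants: 19 angelic acid, (2Z)-2-methylbut-2-enoic acid
Product: 20 (2Z)-2-methylbut-2-en-1-ol
Conditions: LiAlH4, Et2O, 0 °C
Reagents that add atoms: none
Why: Hydride reduction of the carboxylic acid should give the allylic alcohol and leave the Z-trisubstituted alkene unchanged.

Step 12
Reactants: 20 (2Z)-2-methylbut-2-en-1-ol
Product: 21 [(2S,3R)-2,3-dimethyloxiran-2-yl]methanol
Conditions: Ti(OiPr)4 (10 mol%), L-(+)-diethyl tartrate (12 mol%), t-BuOOH, 4 Å MS, CH2Cl2, −20 °C
Reagents that add atoms: tert-butyl hydroperoxide, CC(C)(C)OO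
Why: In the Sharpless asymmetric epoxidation the L-tartrate catalyst should deliver oxygen to the face that gives the (2S,3R)-epoxy alcohol, and syn addition to the Z-alkene keeps the two methyl groups trans.

Step 13
Reactants: 21 epoxy alcohol
Product: 22 (2R,3R)-2,3-dimethyloxirane-2-carboxylic acid
Conditions: RuCl3 (2 mol%), NaIO4, MeCN–CCl4–H2O, 20 °C
Reagents that add atoms: water, O
Why: Catalytic ruthenium tetroxide oxidation should take the primary alcohol through the aldehyde hydrate to the acid without opening the epoxide, the descriptor at C2 changing to R only through the change of priorities.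

Step 14
Reactants: 18 enone diol; 22 epoxy acid
Product: 23 2-O-[(2R,3R)-2,3-dimethyloxirane-2-carbonyl] ester of 18 (C1 hydroxyl free)
Conditions: 22, 2,4,6-trichlorobenzoyl chloride, Et3N, THF, 20 °C; then 18, DMAP, toluene, 0 → 20 °C
Reagents that add atoms: none
Why: Yamaguchi esterification should take place at the allylic C2 hydroxyl, because the C1 hydroxyl is neopentyl-like next to the quaternary C11.

Step 15
Reactants: 23 mono-ester; 19 angelic acid
Product: 24 target, the 1-O-[(2Z)-2-methylbut-2-enoyl] 2-O-[(2R,3R)-2,3-dimethyloxirane-2-carbonyl] diester of 18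
Conditions: 19, 2,4,6-trichlorobenzoyl chloride, Et3N, toluene, 20 °C; then 23, 80 °C
Reagents that add atoms: none
Why: Acylation of the hindered C1 hydroxyl by the mixed anhydride of angelic acid (Yamaguchi conditions without DMAP) should preserve the Z-geometry of the angelate.

Compound list
1 | dimethyl (4S,5S)-2,2-dimethyl-1,3-dioxolane-4,5-dicarboxylate | CC1(C)O[C@H](C(=O)OC)[C@@H](C(=O)OC)O1 | starting material
2 | (4S,5S)-N4,N5-dimethoxy-N4,N5,2,2-tetramethyl-1,3-dioxolane-4,5-dicarboxamide | CC1(C)O[C@H](C(=O)N(C)OC)[C@@H](C(=O)N(C)OC)O1 | intermediate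
3 | (4S,5S)-5-acetyl-N-methoxy-N,2,2-trimethyl-1,3-dioxolane-4-carboxamide | CC1(C)O[C@H](C(C)=O)[C@@H](C(=O)N(C)OC)O1 | intermediate
4 | but-1-yne | C#CCC | starting material
5 | (4S,5S)-5-(2-hydroxyhex-3-yn-2-yl)-N-methoxy-N,2,2-trimethyl-1,3-dioxolane-4-carboxamide (carbinol epimers) | CC1(C)O[C@H](C(C)(O)C#CCC)[C@@H](C(=O)N(C)OC)O1 | intermediate
6 | (4S,5R)-N-methoxy-N,2,2-trimethyl-5-[(2E)-4-oxohex-2-en-2-yl]-1,3-dioxolane-4-carboxamide | CC1(C)O[C@H](/C(C)=C/C(=O)CC)[C@@H](C(=O)N(C)OC)O1 | intermediate
7 | (4S,5R)-5-[(3Z)-4-(tert-butyldimethylsilyloxy)-2-methylhex-3-en-2-yl]-N-methoxy-N,2,2-trimethyl-1,3-dioxolane-4-carboxamide | CC1(C)O[C@H](C(C)(C)/C=C(/CC)O[Si](C)(C)C(C)(C)C)[C@@H](C(=O)N(C)OC)O1 | intermediate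
8 | (4S,5R)-5-[(3Z)-4-(tert-butyldimethylsilyloxy)-2-methylhex-3-en-2-yl]-2,2-dimethyl-1,3-dioxolane-4-carbaldehyde | CC1(C)O[C@H](C(C)(C)/C=C(/CC)O[Si](C)(C)C(C)(C)C)[C@@H](C=O)O1 | intermediate
9 | tert-butyl{[(3Z)-5-{(4R,5R)-5-[(1Z)-2-iodoprop-1-en-1-yl]-2,2-dimethyl-1,3-dioxolan-4-yl}-5-methylhex-3-en-3-yl]oxy}dimethylsilane | CC1(C)O[C@H](C(C)(C)/C=C(/CC)O[Si](C)(C)C(C)(C)C)[C@@H](/C=C(/C)I)O1 | intermediate
10 | ethyl (2E)-3-(4,4,5,5-tetramethyl-1,3,2-dioxaborolan-2-yl)prop-2-enoate | CCOC(=O)/C=C/B1OC(C)(C)C(C)(C)O1 | starting material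
11 | ethyl (2E,4Z)-5-{(4R,5R)-5-[(3Z)-4-(tert-butyldimethylsilyloxy)-2-methylhex-3-en-2-yl]-2,2-dimethyl-1,3-dioxolan-4-yl}-4-methylpenta-2,4-dienoate | CC1(C)O[C@H](C(C)(C)/C=C(/CC)O[Si](C)(C)C(C)(C)C)[C@@H](/C=C(C)\C=C\C(=O)OCC)O1 | intermediate
12 | tetrabutylammonium C10 enolate of 11 (C9–O−, C9=C10; acetonide and dienoate unchanged) | CC1(C)O[C@H](C(C)(C)/C=C(/CC)[O-])[C@@H](/C=C(C)\C=C\C(=O)OCC)O1.CCCC[N+](CCCC)(CCCC)CCCC | intermediate
13 | keto ester with ring A closed: C5 carries CH2CO2Et and C10 carries propanoyl, cis to each other; 1,2-O-isopropylidene; (1R,2R,5R,10S) | CC1(C)O[C@H]2[C@H](O1)C=C(C)[C@H](CC(=O)OCC)[C@H](C(=O)CC)C2(C)C | intermediate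
14 | tetrabutylammonium 1,3-diketonate of the cis-fused bicyclic 7,9-dione; 1,2-O-isopropylidene; (1R,2R,5R,10S) | CC1(C)O[C@H]2[C@H](O1)C=C(C)[C@@H]3CC(=O)C(C)=C([O-])[C@@H]3C2(C)C.CCCC[N+](CCCC)(CCCC)CCCC | intermediate
15 | cis-fused bicyclic silyloxy enone: C7–OSi(i-Pr)3, C7=C8, C9=O, C3=C4; 1,2-O-isopropylidene; (1R,2R,5R,10S) | CC1(C)O[C@H]2[C@H](O1)C=C(C)[C@@H]3CC(O[Si](C(C)C)(C(C)C)C(C)C)=C(C)C(=O)[C@@H]3C2(C)C | intermediate
16 | C9 carbinol of 15 (both C9 epimers) | CC1(C)O[C@H]2[C@H](O1)C=C(C)[C@@H]3CC(O[Si](C(C)C)(C(C)C)C(C)C)=C(C)C(O)[C@@H]3C2(C)C | intermediate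
17 | cis-fused enone acetonide: C7=O, C8=C9, C3=C4; 1,2-O-isopropylidene; (1R,2R,5R,10S) | CC1(C)O[C@H]2[C@H](O1)C=C(C)[C@@H]3CC(=O)C(C)=C[C@@H]3C2(C)C | intermediate
18 | (1R,2R,5R,10S)-1,2-dihydroxy-4,8,11,11-tetramethyl cis-fused bicyclic enone (trans-1,2-diol; C3=C4; C7=O; C8=C9) | O[C@H]1[C@H](O)C=C(C)[C@@H]2CC(=O)C(C)=C[C@@H]2C1(C)C | intermediate
19 | angelic acid, (2Z)-2-methylbut-2-enoic acid | C/C=C(/C)C(=O)O | starting material
20 | (2Z)-2-methylbut-2-en-1-ol | C/C=C(/C)CO | intermediate
21 | [(2S,3R)-2,3-dimethyloxiran-2-yl]methanol | OC[C@]1(C)O[C@@H]1C | intermediate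
22 | (2R,3R)-2,3-dimethyloxirane-2-carboxylic acid | OC(=O)[C@]1(C)O[C@@H]1C | intermediate
23 | 2-O-[(2R,3R)-2,3-dimethyloxirane-2-carbonyl] ester of 18 | O[C@H]1[C@H](OC(=O)[C@]2(C)O[C@@H]2C)C=C(C)[C@@H]2CC(=O)C(C)=C[C@@H]2C1(C)C | intermediate
24 | CNP0332927.1: 1-O-angeloyl 2-O-[(2R,3R)-2,3-dimethyloxirane-2-carbonyl] diester of 18 | C/C=C(/C)C(=O)O[C@H]1[C@H](OC(=O)[C@]2(C)O[C@@H]2C)C=C(C)[C@@H]2CC(=O)C(C)=C[C@@H]2C1(C)C | target

Total step count: 15. Longest linear sequence: 12 (steps 1–10, 14, 15).

Steps most likely to fail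

Step 9. The enolate may add through the transition state that leads to the C10 epimer (trans ring fusion), it may close at C3 (1,6-addition), or the Claisen closure may stall after the Michael addition. The fallback separates the two events and uses a Lewis acid instead of a free enolate. Setting out from 11, a Mukaiyama–Michael cyclisation (TiCl4, CH2Cl2, −78 °C) closes ring A through an open transition state; aqueous work-up gives keto ester 13 as an isolated compound, together with its C10 epimer F1 if that forms. The two are separable, and the C10 epimer F1 is re-equilibrated at C10 with DBU and recycled. Keto ester 13 is then cyclised in a separate Dieckmann condensation (LiHMDS, THF, −78 → 0 °C) and the lithium diketonate is quenched with TIPSOTf, which comes back to the route at 15.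

Step 15. The neopentyl-like C1 hydroxyl may resist acylation, the angelate may isomerise to the tiglate under forcing conditions, or the C2 ester may migrate to O1. The fallback builds the Z-alkene on the ester instead of acylating with angelic acid. Setting out from 23, the C1 hydroxyl is esterified with 2-[bis(2,2,2-trifluoroethoxy)phosphoryl]propanoic acid (DCC, DMAP, CH2Cl2) to the phosphonate ester F2; a Still–Gennari olefination of the phosphonate ester F2 with acetaldehyde (KHMDS, 18-crown-6, THF, −78 °C) then gives the Z-2-methylbut-2-enoate and comes back to the route at 24.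

Step 14. Differentiation of the two hydroxyls may be incomplete, or slow coupling of the hindered α,α-disubstituted glycidic acid may allow acyl migration. The fallback reverses the order of the two esterifications with a temporary protecting group. Setting out from 18, the C2 hydroxyl is silylated selectively (TESOTf, 2,6-lutidine, CH2Cl2, −78 °C) to the C2 triethylsilyl ether F3; the C1 hydroxyl is acylated with the angelic mixed anhydride as in step 15 to the silyl-protected angelate F4; HF·pyridine removes the silyl group to give the C1 angelate F5; Yamaguchi coupling of the C1 angelate F5 with 22 then comes back to the route at 24 and by-passes 23.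

Further compounds
F1 | step 9 | C10 epimer of keto ester 13 (propanoyl at C10 trans to CH2CO2Et at C5) | CC1(C)O[C@H]2[C@H](O1)C=C(C)[C@H](CC(=O)OCC)[C@@H](C(=O)CC)C2(C)C
F2 | step 15 | 1-O-{2-[bis(2,2,2-trifluoroethoxy)phosphoryl]propanoyl} ester of 23 | CC(C(=O)O[C@H]1[C@H](OC(=O)[C@]2(C)O[C@@H]2C)C=C(C)[C@@H]2CC(=O)C(C)=C[C@@H]2C1(C)C)P(=O)(OCC(F)(F)F)OCC(F)(F)F
F3 | step 14 | 2-O-triethylsilyl ether of 18 | O[C@H]1[C@H](O[Si](CC)(CC)CC)C=C(C)[C@@H]2CC(=O)C(C)=C[C@@H]2C1(C)C
F4 | step 14 | 1-O-angeloyl 2-O-triethylsilyl derivative of 18 | C/C=C(/C)C(=O)O[C@H]1[C@H](O[Si](CC)(CC)CC)C=C(C)[C@@H]2CC(=O)C(C)=C[C@@H]2C1(C)C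
F5 | step 14 | 1-O-angeloyl ester of 18 (C2 hydroxyl free) | C/C=C(/C)C(=O)O[C@H]1[C@H](O)C=C(C)[C@@H]2CC(=O)C(C)=C[C@@H]2C1(C)C
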